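**Retrosynthetic overview**
1. Ampelopsin B ⇐ acid-triggered global de-O-alkylation plus Friedel–Crafts closure of the seven-membered ring (resorcinol ring onto the protonated stilbene; sets the third stereocentre) from (2S,3S)-penta-O-cyclopropylmethyl-ε-viniferin.
2. trans-2,3-Diaryl-dihydrobenzofuran ⇐ new asymmetric [4+1]: o-quinone methide (from a racemic sulfone) + chiral 4-alkoxybenzyl sulfonium ylide; forms C2–C3 and C2–O, sets C3 and C2.
3. o-Quinone methide precursor ⇐ aryl Grignard addition to a 2-formyl-resveratrol salicylaldehyde, made from resveratrol (alkylation, Vilsmeier, chelation-controlled mono-dealkylation).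
4. Ring order: all benzene rings come preformed; dihydrofuran in step 11, then cycloheptene in step 12.

**Assumptions (one line each)**
- The target SMILES is read as all-S: (2S,3S)-trans dihydrobenzofuran and S at the cycloheptene ArCH carbon, i.e. the product of acid cyclisation of (2S,3S)-ε-viniferin.
- The sulfide is drawn as the (R)-limonene-derived enantiomer; the sense of induction in step 11 is assigned by analogy to ylide epoxidation and is unverified, so if C3 comes out R the (S)-limonene-derived antipode is used with no other change.
- Solvents and common reagents in the conditions line are not numbered; every skeleton-contributing reactant, intermediate and the target is numbered.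
- CPM = cyclopropylmethyl.

**Route**

Step 1
Reactants: 1 resveratrol; 2 (bromomethyl)cyclopropane
Product: 3 (E)-3,4',5-tris(cyclopropylmethoxy)stilbene
Conditions: 2 (3.6 equiv), K2CO3, KI (cat.), DMF, 70 °C
Reagents that add atoms: (bromomethyl)cyclopropane, BrCC1CC1
Why: Williamson O-alkylation of all three phenols with a primary bromide.

Step 2
Reactants: 3 (E)-3,4',5-tris(cyclopropylmethoxy)stilbene
Product: 4 2,4-bis(cyclopropylmethoxy)-6-[(E)-4-(cyclopropylmethoxy)styryl]benzaldehyde
Conditions: POCl3, DMF, 0 → 50 °C; aq. NaOAc
Reagents that add atoms: DMF, CN(C)C=O (formyl carbon); water, O (aldehyde oxygen on hydrolysis)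
Why: Vilsmeier–Haack formylation at the most nucleophilic arene position (ortho/para to the two OR groups, adjacent to the styryl; two equivalent sites), the regiochemistry known for trimethylresveratrol.

Step 3
Reactants: 4 2,4-bis(cyclopropylmethoxy)-6-[(E)-4-(cyclopropylmethoxy)styryl]benzaldehyde
Product: 5 4-(cyclopropylmethoxy)-2-hydroxy-6-[(E)-4-(cyclopropylmethoxy)styryl]benzaldehyde
Conditions: BCl3 (1.05 equiv), CH2Cl2, −78 → −20 °C; aq. NaHCO3
Reagents that add atoms: none
Why: Chelation-controlled Lewis-acid dealkylation; one equivalent of BCl3 is held in the CHO/ortho-O chelate and cleaves only that ether (classical selective ortho-dealkylation of o-alkoxyaryl carbonyls).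

Step 4
Reactants: 6 5-bromoresorcinol; 2 (bromomethyl)cyclopropane
Product: 7 1-bromo-3,5-bis(cyclopropylmethoxy)benzene
Conditions: 2 (2.4 equiv), K2CO3, DMF, 70 °C
Reagents that add atoms: (bromomethyl)cyclopropane, BrCC1CC1
Why: Williamson O-alkylation.

Step 5
Reactants: 5 4-(cyclopropylmethoxy)-2-hydroxy-6-[(E)-4-(cyclopropylmethoxy)styryl]benzaldehyde; 7 1-bromo-3,5-bis(cyclopropylmethoxy)benzene
Product: 8 rac-2-{[3,5-bis(cyclopropylmethoxy)phenyl](hydroxy)methyl}-5-(cyclopropylmethoxy)-3-[(E)-4-(cyclopropylmethoxy)styryl]phenol (used crude)
Conditions: 7, Mg, THF, reflux → ArMgBr (2.5 equiv); then 5, THF, 0 °C → rt; aq. NH4Cl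
Reagents that add atoms: none (both partners are numbered reactants)
Why: Grignard 1,2-addition to the salicylaldehyde (first equivalent deprotonates the phenol); the new carbinol centre is racemic and is erased later at the o-quinone methide stage.

Step 6
Reactants: 8 rac-o-hydroxybenzhydrol
Product: 9 rac-2-{[3,5-bis(cyclopropylmethoxy)phenyl](p-tolylsulfonyl)methyl}-5-(cyclopropylmethoxy)-3-[(E)-4-(cyclopropylmethoxy)styryl]phenol
Conditions: p-TolSO2Na (3 equiv), HCO2H (10 equiv), THF–H2O 4:1, 0 °C → rt
Reagents that add atoms: sodium p-toluenesulfinate, Cc1ccc(S(=O)[O-])cc1.[Na+]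
Why: Weak-acid ionisation of the electron-rich o-hydroxybenzhydrol to the o-quinone methide and S-capture by sulfinate gives the standard bench-stable latent o-quinone methide; the weak acid is chosen to avoid stilbene protonation or cation–olefin cyclisation.

Step 7
Reactants: 10 4-hydroxybenzyl alcohol; 2 (bromomethyl)cyclopropane
Product: 11 [4-(cyclopropylmethoxy)phenyl]methanol
Conditions: 2 (1.1 equiv), K2CO3, acetone, reflux
Reagents that add atoms: (bromomethyl)cyclopropane, BrCC1CC1
Why: Williamson alkylation, chemoselective for the phenol (pKa about 10) over the benzylic alcohol.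

Step 8
Reactants: 11 [4-(cyclopropylmethoxy)phenyl]methanol
Product: 12 1-(bromomethyl)-4-(cyclopropylmethoxy)benzene (used immediately)
Conditions: CBr4, PPh3, CH2Cl2, 0 °C
Reagents that add atoms: carbon tetrabromide, BrC(Br)(Br)Br
Why: Appel bromination under neutral conditions, avoiding HBr with the labile p-alkoxybenzyl bromide.

Step 9
Reactants: 13 (R)-(+)-limonene
Product: 14 (1R,4R,5R)-4,7,7-trimethyl-6-thiabicyclo[3.2.1]octane (isothiocineole)
Conditions: S8, γ-terpinene, neat, 110 °C, 16 h; distil
Reagents that add atoms: sulfur, S1SSSSSSS1 (γ-terpinene donates H only)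
Why: Known one-step radical thia-bicyclisation of limonene (S bridges the isopropenyl carbon and ring C2, with γ-terpinene as H-atom donor); the stereocentres derive from limonene C4.

Step 10
Reactants: 12 1-(bromomethyl)-4-(cyclopropylmethoxy)benzene; 14 (1R,4R,5R)-isothiocineole
Product: 15 (1R,4R,5R,6R)-6-[4-(cyclopropylmethoxy)benzyl]-4,7,7-trimethyl-6-thiabicyclo[3.2.1]octan-6-ium tetrafluoroborate (benzyl on the exo sulfur lone pair, single diastereomer)
Conditions: AgBF4 (1.05 equiv), CH2Cl2, −20 °C → rt, dark; crystallise
Reagents that add atoms: silver tetrafluoroborate, [Ag+].F[B-](F)(F)F (BF4 counter-ion)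
Why: Ag-assisted S-alkylation of the sulfide on its less hindered lone pair, the standard preparation of isothiocineole benzylsulfonium salts.

Step 11 (new transformation)
Reactants: 9 rac-2-[aryl(tosyl)methyl]phenol; 15 S-[4-(cyclopropylmethoxy)benzyl]isothiocineolium tetrafluoroborate (1.4 equiv)
Product: 16 (2S,3S)-3-[3,5-bis(cyclopropylmethoxy)phenyl]-6-(cyclopropylmethoxy)-2-[4-(cyclopropylmethoxy)phenyl]-4-[(E)-4-(cyclopropylmethoxy)styryl]-2,3-dihydrobenzofuran (penta-O-CPM-ε-viniferin)
Conditions: P2-Et phosphazene base (2.6 equiv), CH2Cl2, −78 → −20 °C; chromatography to remove any cis isomer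
Reagents that add atoms: none (both partners are numbered reactants)
Why: Proposed new method: the base converts 9 into the planar o-quinone methide (loss of TolSO2⁻, erasing the racemic centre) and 15 into its semi-stabilised benzylic ylide; irreversible, aromatising 1,4-addition of the single exposed ylide face to the methide carbon in the anti mode sets C3 (S) and the S⁺-bearing carbon, and the phenoxide then displaces the neutral chiral sulfide (the leaving group, which can be recovered and reused) by 5-exo-tet SN2 with inversion to give the trans-(2S,3S) ring (formal [4+1]); the closest known reactions are isothiocineole-mediated asymmetric ylide epoxidation/aziridination and [4+1] annulations of o-quinone methides with carbonyl-stabilised sulfur or ammonium ylides, and an asymmetric benzylidene [4+1] from a chiral sulfonium salt has not been shown. Any cis isomer must be removed here because it is expected to be the C3-epimer and would erode ee after step 12.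

Step 12
Reactants: 16 (2S,3S)-penta-O-CPM-ε-viniferin
Product: 17 ampelopsin B (all-S, target)
Conditions: 12 M aq. HCl, THF, 50 °C, degassed
Reagents that add atoms: none
Why: Strong acid cleaves the five CPM ethers (SN1 via the cyclopropylcarbinyl cation) and protonates the stilbene to a p-oxybenzyl cation that undergoes intramolecular Friedel–Crafts alkylation by C2' of the resorcinol ring, closing the seven-membered ring with the new aryl anti to C2 under control of C3 (the established ε-viniferin → ampelopsin B cyclisation, run as the one-pot CPM deprotection/cyclisation known in the racemic series); C2 can only equilibrate to trans by reversible C–O ionisation and C3 is untouched.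

**Compound list**
1 | resveratrol | Oc1ccc(/C=C/c2cc(O)cc(O)c2)cc1 | starting material
2 | (bromomethyl)cyclopropane | BrCC1CC1 | starting material
3 | (E)-3,4',5-tris(cyclopropylmethoxy)stilbene | C1CC1COc1ccc(/C=C/c2cc(OCC3CC3)cc(OCC3CC3)c2)cc1 | intermediate
4 | 2,4-bis(cyclopropylmethoxy)-6-[(E)-4-(cyclopropylmethoxy)styryl]benzaldehyde | O=Cc1c(OCC2CC2)cc(OCC2CC2)cc1/C=C/c1ccc(OCC2CC2)cc1 | intermediate
5 | 4-(cyclopropylmethoxy)-2-hydroxy-6-[(E)-4-(cyclopropylmethoxy)styryl]benzaldehyde | O=Cc1c(O)cc(OCC2CC2)cc1/C=C/c1ccc(OCC2CC2)cc1 | intermediate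
6 | 5-bromoresorcinol | Oc1cc(O)cc(Br)c1 | starting material
7 | 1-bromo-3,5-bis(cyclopropylmethoxy)benzene | Brc1cc(OCC2CC2)cc(OCC2CC2)c1 | intermediate
8 | rac o-hydroxybenzhydrol (carbinol centre racemic) | OC(c1cc(OCC2CC2)cc(OCC2CC2)c1)c1c(O)cc(OCC2CC2)cc1/C=C/c1ccc(OCC2CC2)cc1 | intermediate
9 | rac 2-[aryl(tosyl)methyl]phenol (sulfone centre racemic) | Cc1ccc(cc1)S(=O)(=O)C(c1cc(OCC2CC2)cc(OCC2CC2)c1)c1c(O)cc(OCC2CC2)cc1/C=C/c1ccc(OCC2CC2)cc1 | intermediate
10 | 4-hydroxybenzyl alcohol | OCc1ccc(O)cc1 | starting material
11 | [4-(cyclopropylmethoxy)phenyl]methanol | OCc1ccc(OCC2CC2)cc1 | intermediate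
12 | 1-(bromomethyl)-4-(cyclopropylmethoxy)benzene | BrCc1ccc(OCC2CC2)cc1 | intermediate
13 | (R)-(+)-limonene | CC1=CC[C@@H](CC1)C(C)=C | starting material
14 | (1R,4R,5R)-isothiocineole | C[C@@H]1CC[C@@H]2C[C@H]1SC2(C)C | intermediate
15 | (1R,4R,5R,6R)-S-[4-(cyclopropylmethoxy)benzyl]isothiocineolium tetrafluoroborate | C[C@@H]1CC[C@@H]2C[C@H]1[S@@+](Cc1ccc(OCC3CC3)cc1)C2(C)C.F[B-](F)(F)F | intermediate
16 | (2S,3S)-penta-O-cyclopropylmethyl-ε-viniferin | C1CC1COc1ccc(/C=C/c2cc(OCC3CC3)cc3c2[C@H](c2cc(OCC4CC4)cc(OCC4CC4)c2)[C@@H](c2ccc(OCC4CC4)cc2)O3)cc1 | intermediate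
17 | ampelopsin B | Oc1ccc([C@@H]2Cc3cc(O)cc4c3[C@H](c3cc(O)cc(O)c32)[C@@H](c2ccc(O)cc2)O4)cc1 | target

**Totals**
Total steps: 12. Longest linear sequence: 7 (steps 1, 2, 3, 5, 6, 11, 12 from resveratrol).

**Three steps most likely to fail, with fallbacks**
1. Step 11 (proposed asymmetric [4+1]). Risks: insufficient facial control at the o-quinone methide carbon (which is the C3 stereocentre), o-quinone methide oligomerisation, and ylide decomposition. Fallback with known chemistry: Rh(II) donor/donor-carbene C–H insertion. Oxidise 8 (MnO2) to the 2-hydroxybenzophenone, O-alkylate with 12, form the hydrazone, oxidise to the diaryldiazomethane (MnO2), and insert into the benzylic ether C–H with Rh2(PTAD)4 (enantiomer chosen to give 3S). This gives the cis-2,3-diaryl-dihydrobenzofuran, which step 12 converts to trans by C2 epimerisation while cyclising.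
2. Step 12 (one-pot deprotection/cyclisation). Risks: competing dihydrofuran opening to ampelopsin D/F-type skeletons, and C-alkylation of the polyphenol by CPM-derived cations. Fallback: run the sequence in a benzyl-ether series (BnBr in steps 1, 4 and 7) and close the seven-membered ring on the fully protected stilbene with a mild acid (TsOH or TFA, CH2Cl2, low temperature). Then remove the benzyl groups in a separate step with BCl3/pentamethylbenzene at −78 °C (cation scavenger), or by hydrogenolysis (H2, Pd(OH)2/C) if the benzylic C2–O bond survives, so the free polyphenol never meets hot strong acid.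
3. Step 6 (sulfone formation on a very electron-rich benzhydrol bearing an ortho-styryl group). Risks: cation–olefin (indane-forming) cyclisation or oligomerisation under acid, and a labile product. Fallback: generate the o-quinone methide under purely anionic conditions. Protect 5 as its O-Boc carbonate, add the aryllithium from 7 at −78 °C (carbonate migrates to the benzylic oxygen), then release the o-quinone methide with MgBr2·OEt2 in the presence of the preformed ylide, with no acid and no isolated sulfone.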